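**Plan**
- Retrosynthesis first cuts the four benzyl ether O–C bonds and the C3–OMe bond, leading back to a 3-iodo-4H-chromen-4-one.
- Ring C is then opened at O1–C2 and C3–I. The enabling feature is the C2=C3 unit of ring C, with O1 on C2 and a heteroatom on C3 next to the C4 carbonyl: it corresponds to the alkyne of an aryl alkynyl ketone. Ring A carries two equivalent ortho oxygens (the future O1 and 5-O), so either can close the ring.
- The ynone is cut at the C4–C3 bond into a ring A benzaldehyde (from syringol) and a ring B arylacetylene (from 3,4-bis(benzyloxy)benzaldehyde).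
- Forward: the ring A aldehyde (steps 1 to 5) and the ring B alkyne (steps 6 to 9) are joined by acetylide addition and oxidation. Ring C is the only ring formed and closes in the ICl step. The C3 iodide is then converted to OH and OMe, and the benzyl ethers are removed last.
- Stereochemistry: the target has no stereocentre. The one carbinol centre formed at fragment union is racemic and is erased by oxidation.

Key step: step 12

Remark: benzyl bromide, DMF, iodomethane and the other reagents are not numbered; only compounds that carry the growing skeleton are.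

Step 1
Reactants: 1 2,6-dimethoxyphenol (syringol)
Product: 2 2-(benzyloxy)-1,3-dimethoxybenzene
Conditions: BnBr, K2CO3, DMF, rt
Reagents that add atoms: benzyl bromide, BrCc1ccccc1
Why: Williamson ether synthesis on an acidic, unhindered-at-oxygen phenol, for which K2CO3/DMF benzylation is routine.

Step 2
Reactants: 2 2-(benzyloxy)-1,3-dimethoxybenzene
Product: 3 3-(benzyloxy)-1,5-dibromo-2,4-dimethoxybenzene
Conditions: NBS (2.2 equiv), MeCN, 0 °C to rt, dark
Reagents that add atoms: N-bromosuccinimide, O=C1CCC(=O)N1Br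
Why: Electrophilic aromatic bromination, in which each methoxy group directs to its free ortho/para position, whereas the central benzyloxy group is flanked on both sides, twisted out of conjugation, and leaves its para position untouched.

Step 3
Reactants: 3 3-(benzyloxy)-1,5-dibromo-2,4-dimethoxybenzene
Product: 4 5-(benzyloxy)-4,6-dimethoxybenzene-1,3-diol
Conditions: Pd2(dba)3 (cat.), tBuXPhos (cat.), KOH, 1,4-dioxane/H2O, 100 °C; then dilute HCl
Reagents that add atoms: potassium hydroxide, [K+].[OH-]
Why: Palladium-catalysed hydroxylation of aryl bromides with KOH and a bulky biaryl phosphine (Buchwald-type C–O coupling) is established for electron-rich ortho-alkoxy bromides, and the methyl and benzyl ethers are inert to hot aqueous hydroxide.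

Step 4
Reactants: 4 5-(benzyloxy)-4,6-dimethoxybenzene-1,3-diol
Product: 5 1,3,5-tris(benzyloxy)-2,4-dimethoxybenzene
Conditions: BnBr, K2CO3, DMF, rt to 50 °C, under argon
Reagents that add atoms: benzyl bromide, BrCc1ccccc1
Why: Williamson ether synthesis in a polar aprotic solvent, which favours O- over C-benzylation of the electron-rich resorcinol.

Step 5
Reactants: 5 1,3,5-tris(benzyloxy)-2,4-dimethoxybenzene
Product: 7 2,4,6-tris(benzyloxy)-3,5-dimethoxybenzaldehyde, via benzylidene(dimethyl)iminium chloride 6 (not isolated)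
Conditions: POCl3, DMF, 0 to 70 °C; then ice-water
Reagents that add atoms: N,N-dimethylformamide, CN(C)C=O; water, O
Why: Vilsmeier–Haack formylation at the single remaining ring position, which is activated by two ortho and one para alkoxy groups as in phloroglucinol triethers, while the unactivated benzyl rings do not react.

Step 6
Reactants: 8 3,4-bis(benzyloxy)benzaldehyde
Product: 10 3,4-bis(benzyloxy)phenol, via 3,4-bis(benzyloxy)phenyl formate 9 (not isolated)
Conditions: mCPBA, CH2Cl2, 0 °C to rt; aq. NaHCO3 wash; then K2CO3 (0.1 equiv), MeOH, rt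
Reagents that add atoms: 3-chloroperbenzoic acid, OOC(=O)c1cccc(Cl)c1
Why: Baeyer–Villiger (Dakin-type) oxidation, in which the electron-rich aryl group migrates in preference to hydrogen, followed by base-catalysed methanolysis of the labile aryl formate.

Step 7
Reactants: 10 3,4-bis(benzyloxy)phenol
Product: 11 1,2-bis(benzyloxy)-4-methoxybenzene
Conditions: MeI, K2CO3, acetone, reflux
Reagents that add atoms: iodomethane, CI
Why: Williamson O-methylation of the only free phenol.

Step 8
Reactants: 11 1,2-bis(benzyloxy)-4-methoxybenzene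
Product: 13 4,5-bis(benzyloxy)-2-methoxybenzaldehyde, via benzylidene(dimethyl)iminium chloride 12 (not isolated)
Conditions: POCl3, DMF, 0 to 60 °C; then ice-water
Reagents that add atoms: N,N-dimethylformamide, CN(C)C=O; water, O
Why: Vilsmeier–Haack formylation of a 1,2,4-trialkoxybenzene, which should occur at C5 (ortho to the methoxy group and para to a benzyloxy group), the least hindered and most activated site, as in the formylation of 1,2,4-trimethoxybenzene.

Step 9
Reactants: 13 4,5-bis(benzyloxy)-2-methoxybenzaldehyde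
Product: 14 1,2-bis(benzyloxy)-4-ethynyl-5-methoxybenzene
Conditions: dimethyl (1-diazo-2-oxopropyl)phosphonate, K2CO3, MeOH/THF, rt
Reagents that add atoms: dimethyl (1-diazo-2-oxopropyl)phosphonate, CC(=O)C(=[N+]=[N-])P(=O)(OC)OC
Why: Seyferth–Gilbert homologation in the Ohira–Bestmann variant, which converts non-enolisable aryl aldehydes into terminal alkynes under mild carbonate conditions that leave the ethers untouched.

Step 10
Reactants: 14 1,2-bis(benzyloxy)-4-ethynyl-5-methoxybenzene; 7 2,4,6-tris(benzyloxy)-3,5-dimethoxybenzaldehyde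
Product: 16 rac-3-[4,5-bis(benzyloxy)-2-methoxyphenyl]-1-[2,4,6-tris(benzyloxy)-3,5-dimethoxyphenyl]prop-2-yn-1-ol, via lithium arylacetylide 15 (not isolated)
Conditions: n-BuLi, THF, -78 °C; then 7, -78 to 0 °C; H2O
Reagents that add atoms: none
Why: 1,2-Addition of a lithium acetylide to a non-enolisable aryl aldehyde, in which the new carbinol centre is formed without control as a racemate and is removed by the oxidation of step 11.

Step 11
Reactants: 16 rac-3-[4,5-bis(benzyloxy)-2-methoxyphenyl]-1-[2,4,6-tris(benzyloxy)-3,5-dimethoxyphenyl]prop-2-yn-1-ol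
Product: 17 3-[4,5-bis(benzyloxy)-2-methoxyphenyl]-1-[2,4,6-tris(benzyloxy)-3,5-dimethoxyphenyl]prop-2-yn-1-one
Conditions: MnO2 (activated, excess), CH2Cl2, rt
Reagents that add atoms: none
Why: MnO2 oxidation of a doubly activated (benzylic and propargylic) secondary alcohol to the ynone under neutral conditions that avoid ionisation of the acid-sensitive carbinol.

Step 12
Reactants: 17 3-[4,5-bis(benzyloxy)-2-methoxyphenyl]-1-[2,4,6-tris(benzyloxy)-3,5-dimethoxyphenyl]prop-2-yn-1-one
Product: 18 5,7-bis(benzyloxy)-2-[4,5-bis(benzyloxy)-2-methoxyphenyl]-3-iodo-6,8-dimethoxy-4H-chromen-4-one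
Conditions: ICl (1.1 equiv, 1 M in CH2Cl2), CH2Cl2, -78 °C, dark; then aq. Na2S2O3
Reagents that add atoms: iodine monochloride, ClI
Why: ICl should add to the alkyne of 17 as an iodonium ion whose positive charge sits mainly on the carbon β to the ketone, where the electron-rich ring B stabilises it, and an ortho benzyloxy oxygen of ring A attacks that carbon while iodine stays on the α-carbon. The resulting benzyl oxonium ion is dealkylated by chloride in an SN2 step, releasing benzyl chloride and the neutral 4H-chromen-4-one, so that O1–C2 and C3–I are formed in one operation. The closest known reaction type is the iodine monochloride cyclisation of 2-alkoxyaryl alkynyl ketones to 3-iodochromones. Ring C closes in the 6-endo-dig mode and no stereocentre is created. The step needs attack at the β-carbon instead of 5-exo attack by ring A at the α-carbon or 5-endo attack by the 2-methoxy oxygen of ring B at the α-carbon, and both alternatives would require positive charge next to the carbonyl, which the ynone polarisation disfavours; the two ortho benzyl ethers of ring A are equivalent, so either closure gives the same product. Arene iodination should be limited because ring A is fully substituted and ring B is deactivated by the conjugated ynone, and only a slight excess of ICl is used at -78 °C.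

Step 13
Reactants: 18 5,7-bis(benzyloxy)-2-[4,5-bis(benzyloxy)-2-methoxyphenyl]-3-iodo-6,8-dimethoxy-4H-chromen-4-one
Product: 21 5,7-bis(benzyloxy)-2-[4,5-bis(benzyloxy)-2-methoxyphenyl]-3-hydroxy-6,8-dimethoxy-4H-chromen-4-one, via 4-oxochromen-3-ylmagnesium chloride 19 (not isolated), via dimethyl 4-oxochromen-3-ylboronate 20 (not isolated)
Conditions: iPrMgCl·LiCl, THF, -78 °C; B(OMe)3, -78 to 0 °C; then AcOH, 30% H2O2, 0 °C to rt
Reagents that add atoms: hydrogen peroxide, OO
Why: Iodine–magnesium exchange of the alkenyl iodide with the LiCl-activated isopropyl Grignard reagent should be fast at -78 °C on this vinylogous ester, borylation traps the 3-metallated chromone before it can ring-open, and peroxide oxidation of the C–B bond with 1,2-migration to oxygen (Hawthorne-type phenol synthesis) gives the flavonol.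

Step 14
Reactants: 21 5,7-bis(benzyloxy)-2-[4,5-bis(benzyloxy)-2-methoxyphenyl]-3-hydroxy-6,8-dimethoxy-4H-chromen-4-one
Product: 22 5,7-bis(benzyloxy)-2-[4,5-bis(benzyloxy)-2-methoxyphenyl]-3,6,8-trimethoxy-4H-chromen-4-one
Conditions: MeI, K2CO3, acetone, reflux
Reagents that add atoms: iodomethane, CI
Why: Williamson O-methylation of the flavonol 3-OH, the only free hydroxyl group, as is classical for 3-hydroxyflavones.

Step 15
Reactants: 22 5,7-bis(benzyloxy)-2-[4,5-bis(benzyloxy)-2-methoxyphenyl]-3,6,8-trimethoxy-4H-chromen-4-one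
Product: 23 2-(4,5-dihydroxy-2-methoxyphenyl)-5,7-dihydroxy-3,6,8-trimethoxy-4H-chromen-4-one (5,7,4',5'-tetrahydroxy-3,6,8,2'-tetramethoxyflavone)
Conditions: H2 (1 atm), 10% Pd/C, EtOAc/MeOH, rt, work-up under argon
Reagents that add atoms: none
Why: Catalytic hydrogenolysis of the four aryl benzyl ethers over Pd/C, which leaves the methyl ethers and the tetrasubstituted, conjugated C2=C3 bond of the chromone intact.

**Compound list**
1 | 2,6-dimethoxyphenol (syringol) | COc1cccc(OC)c1O | starting material
2 | 2-(benzyloxy)-1,3-dimethoxybenzene | COc1cccc(OC)c1OCc1ccccc1 | intermediate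
3 | 3-(benzyloxy)-1,5-dibromo-2,4-dimethoxybenzene | COc1c(Br)cc(Br)c(OC)c1OCc1ccccc1 | intermediate
4 | 5-(benzyloxy)-4,6-dimethoxybenzene-1,3-diol | COc1c(O)cc(O)c(OC)c1OCc1ccccc1 | intermediate
5 | 1,3,5-tris(benzyloxy)-2,4-dimethoxybenzene | COc1c(OCc2ccccc2)cc(OCc2ccccc2)c(OC)c1OCc1ccccc1 | intermediate
6 | N-{[2,4,6-tris(benzyloxy)-3,5-dimethoxyphenyl]methylidene}-N-methylmethanaminium chloride | C[N+](C)=Cc1c(OCc2ccccc2)c(OC)c(OCc2ccccc2)c(OC)c1OCc1ccccc1.[Cl-] | intermediate
7 | 2,4,6-tris(benzyloxy)-3,5-dimethoxybenzaldehyde | O=Cc1c(OCc2ccccc2)c(OC)c(OCc2ccccc2)c(OC)c1OCc1ccccc1 | intermediate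
8 | 3,4-bis(benzyloxy)benzaldehyde | O=Cc1ccc(OCc2ccccc2)c(OCc2ccccc2)c1 | starting material
9 | 3,4-bis(benzyloxy)phenyl formate | O=COc1ccc(OCc2ccccc2)c(OCc2ccccc2)c1 | intermediate
10 | 3,4-bis(benzyloxy)phenol | Oc1ccc(OCc2ccccc2)c(OCc2ccccc2)c1 | intermediate
11 | 1,2-bis(benzyloxy)-4-methoxybenzene | COc1ccc(OCc2ccccc2)c(OCc2ccccc2)c1 | intermediate
12 | N-{[4,5-bis(benzyloxy)-2-methoxyphenyl]methylidene}-N-methylmethanaminium chloride | COc1cc(OCc2ccccc2)c(OCc2ccccc2)cc1C=[N+](C)C.[Cl-] | intermediate
13 | 4,5-bis(benzyloxy)-2-methoxybenzaldehyde | COc1cc(OCc2ccccc2)c(OCc2ccccc2)cc1C=O | intermediate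
14 | 1,2-bis(benzyloxy)-4-ethynyl-5-methoxybenzene | COc1cc(OCc2ccccc2)c(OCc2ccccc2)cc1C#C | intermediate
15 | lithium [4,5-bis(benzyloxy)-2-methoxyphenyl]acetylide | COc1cc(OCc2ccccc2)c(OCc2ccccc2)cc1C#C[Li] | intermediate
16 | rac-3-[4,5-bis(benzyloxy)-2-methoxyphenyl]-1-[2,4,6-tris(benzyloxy)-3,5-dimethoxyphenyl]prop-2-yn-1-ol (racemic) | COc1cc(OCc2ccccc2)c(OCc2ccccc2)cc1C#CC(O)c1c(OCc2ccccc2)c(OC)c(OCc2ccccc2)c(OC)c1OCc1ccccc1 | intermediate
17 | 3-[4,5-bis(benzyloxy)-2-methoxyphenyl]-1-[2,4,6-tris(benzyloxy)-3,5-dimethoxyphenyl]prop-2-yn-1-one | COc1cc(OCc2ccccc2)c(OCc2ccccc2)cc1C#CC(=O)c1c(OCc2ccccc2)c(OC)c(OCc2ccccc2)c(OC)c1OCc1ccccc1 | intermediate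
18 | 5,7-bis(benzyloxy)-2-[4,5-bis(benzyloxy)-2-methoxyphenyl]-3-iodo-6,8-dimethoxy-4H-chromen-4-one | COc1cc(OCc2ccccc2)c(OCc2ccccc2)cc1-c1oc2c(OC)c(OCc3ccccc3)c(OC)c(OCc3ccccc3)c2c(=O)c1I | intermediate
19 | {5,7-bis(benzyloxy)-2-[4,5-bis(benzyloxy)-2-methoxyphenyl]-6,8-dimethoxy-4-oxo-4H-chromen-3-yl}magnesium chloride | COc1cc(OCc2ccccc2)c(OCc2ccccc2)cc1-c1oc2c(OC)c(OCc3ccccc3)c(OC)c(OCc3ccccc3)c2c(=O)c1[Mg]Cl | intermediate
20 | dimethyl {5,7-bis(benzyloxy)-2-[4,5-bis(benzyloxy)-2-methoxyphenyl]-6,8-dimethoxy-4-oxo-4H-chromen-3-yl}boronate | COc1cc(OCc2ccccc2)c(OCc2ccccc2)cc1-c1oc2c(OC)c(OCc3ccccc3)c(OC)c(OCc3ccccc3)c2c(=O)c1B(OC)OC | intermediate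
21 | 5,7-bis(benzyloxy)-2-[4,5-bis(benzyloxy)-2-methoxyphenyl]-3-hydroxy-6,8-dimethoxy-4H-chromen-4-one | COc1cc(OCc2ccccc2)c(OCc2ccccc2)cc1-c1oc2c(OC)c(OCc3ccccc3)c(OC)c(OCc3ccccc3)c2c(=O)c1O | intermediate
22 | 5,7-bis(benzyloxy)-2-[4,5-bis(benzyloxy)-2-methoxyphenyl]-3,6,8-trimethoxy-4H-chromen-4-one | COc1cc(OCc2ccccc2)c(OCc2ccccc2)cc1-c1oc2c(OC)c(OCc3ccccc3)c(OC)c(OCc3ccccc3)c2c(=O)c1OC | intermediate
23 | 2-(4,5-dihydroxy-2-methoxyphenyl)-5,7-dihydroxy-3,6,8-trimethoxy-4H-chromen-4-one (5,7,4',5'-tetrahydroxy-3,6,8,2'-tetramethoxyflavone) | COc1cc(O)c(O)cc1-c1oc2c(OC)c(O)c(OC)c(O)c2c(=O)c1OC | target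

Total step count: 15.
Longest linear sequence: 11 steps (steps 1 to 5, then 10 to 15); the ring B branch (steps 6 to 9) joins at step 10.

**Steps most likely to fail**

1. Step 12 (ring C closure). What may go wrong: capture of the iodonium ion by the 2-methoxy oxygen of ring B in a 5-endo closure, plain addition of ICl across the alkyne, or iodination of ring B, so that ring C does not form cleanly. Fallback: setting out from ynone 17, one of the two equivalent ortho benzyl ethers would be removed by carbonyl-directed cleavage with BCl3 (1 equiv, CH2Cl2, -78 °C). This should give 1-[2,4-bis(benzyloxy)-6-hydroxy-3,5-dimethoxyphenyl]-3-[4,5-bis(benzyloxy)-2-methoxyphenyl]prop-2-yn-1-one F1. Et2NH in EtOH would then add to the ynone and the free phenol would displace the amine, closing ring C in the 6-endo sense to 5,7-bis(benzyloxy)-2-[4,5-bis(benzyloxy)-2-methoxyphenyl]-6,8-dimethoxy-4H-chromen-4-one F2. Deprotonation at C3 with LDA (THF, -78 °C) and quenching with I2 would deliver 18, where the route is rejoined.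

2. Step 13 (iodide to hydroxyl). What may go wrong: ring opening of the 3-magnesiated chromone by β-elimination of the ring oxygen, protonation to the de-iodinated flavone, or addition of the Grignard reagent to the C4 carbonyl before exchange. Fallback: setting out from iodide 18, a copper-catalysed Ullmann-type C–O coupling with methanol (CuI, 3,4,7,8-tetramethyl-1,10-phenanthroline, Cs2CO3, MeOH/toluene, 80 °C) would install the C3 methoxy group directly. The route is rejoined at 22, bypassing 21 and step 14; this detour makes no new compound (F0).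

3. Step 3 (double hydroxylation). What may go wrong: stalling of the second C–O coupling because the intermediate bromophenoxide is too electron-rich for oxidative addition, or reductive loss of bromine. Fallback: setting out from dibromide 3, Miyaura borylation (B2pin2, PdCl2(dppf), KOAc, 1,4-dioxane, 90 °C) should give 2,2'-[5-(benzyloxy)-4,6-dimethoxy-1,3-phenylene]bis(4,4,5,5-tetramethyl-1,3,2-dioxaborolane) F3. Oxidation of both C–B bonds with 30% H2O2 in THF/pH 7 buffer would give diol 4, where the route is rejoined.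

**Further compounds**
F1 | step 12 | 1-[2,4-bis(benzyloxy)-6-hydroxy-3,5-dimethoxyphenyl]-3-[4,5-bis(benzyloxy)-2-methoxyphenyl]prop-2-yn-1-one | COc1cc(OCc2ccccc2)c(OCc2ccccc2)cc1C#CC(=O)c1c(O)c(OC)c(OCc2ccccc2)c(OC)c1OCc1ccccc1
F2 | step 12 | 5,7-bis(benzyloxy)-2-[4,5-bis(benzyloxy)-2-methoxyphenyl]-6,8-dimethoxy-4H-chromen-4-one | COc1cc(OCc2ccccc2)c(OCc2ccccc2)cc1-c1oc2c(OC)c(OCc3ccccc3)c(OC)c(OCc3ccccc3)c2c(=O)c1
F0 | step 13 | none | none
F3 | step 3 | 2,2'-[5-(benzyloxy)-4,6-dimethoxy-1,3-phenylene]bis(4,4,5,5-tetramethyl-1,3,2-dioxaborolane) | COc1c(B2OC(C)(C)C(C)(C)O2)cc(B2OC(C)(C)C(C)(C)O2)c(OC)c1OCc1ccccc1
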